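Minutes of working free enzyme are the unit to reckon in here. Take as a working assumption that c(free enzyme) multiplies each rate. While that concentration holds, substrate then falls in a pseudo-first-order way, and a flask's progress is counted in the minutes its free enzyme works.

| flask | substrate | free enzyme | temperature | remark | time |
|---|---|---|---|---|---|
| epsilon | 6 mM | 0.01 mol% | 37 °C | run made earlier |  |
| Wednesday's | 12 mM | 0.01 mol% | 67 °C |  | 1.0 h |
| Tuesday's | 12 mM | 0.01 mol% | 52 °C |  | 1.0 h |
| Monday's | 12 mM | 0.01 mol% | 37 °C |  | 1.0 h |

- epsilon (time / min: target / %, substrate / %): 0.500: 44, 55; 0.833: 64, 29; 1.50: 76, 12; 3.00: 62, 1; 6.00: 41, 0

(scatter of a reading: 1.5 percentage points)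

* which of the two there is more of at the end, Wednesday's (target / isomer of the product)
* which of the two there is more of at the end, Tuesday's (target / isomer of the product)
* which of the two there is more of at the end, Monday's (target / isomer of the product)
* target at the end, in percent of the substrate charged, Wednesday's
* target at the end, in percent of the substrate charged, Tuesday's
* target at the end, in percent of the substrate charged, Monday's

- the numbers in the tables scatter with a standard deviation of 1.5 percentage points
- the earlier runs do not show what temperature does; that part of a forecast is a guess
- no earlier run changes the charge of free enzyme; that part of a forecast is a guess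

Read the constant from the epsilon run: substrate goes from 55% at 0.500 min to 12% at 1.50 min, which gives 1.52 /min as a reading with its scatter. Scale it by the charge of free enzyme to get the full-charge constant, the pace of substrate per minute of working free enzyme on Monday's charge at the epsilon temperature: 3.04 /min.

Now turn the question round and ask what target's lead over isomer of the product at the end of Monday's would require. In the epsilon run, target still leads at 3.00 min, with 62% against 37.0% by balance. At 6.00 min it trails, with 41% against 59.0%. On Monday's charge the crossing therefore moves to between 1.50 min and 3.00 min of working time, so Monday's free enzyme would have to stop before the crossing, by 3.00 min of working time at the latest. Yet the epsilon run shows target still falling up to 6.00 min, which is longer than that latest stop. I therefore commit to isomer of the product ahead on Monday's. For Tuesday's and Wednesday's the temperature is unread, so which side each falls on is a guess.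

The forecast gave target 22% on Monday's, 28% on Tuesday's and 55% on Wednesday's, saying of the hottest flask “my guess is that the enzyme dies within minutes”.

The flasks give target 24.4% on Monday's, 78.5% on Tuesday's and 9.65% on Wednesday's, and the larger of the pair is isomer of the product, target and target in that order. Wednesday's ends with 90.3% substrate and unfolded enzyme at 100% of the catalyst charged, and its target stands at 9.65% at 10.0 h. Put 3.04 /min to it: the substrate consumed on Wednesday's equals 0.0335 min of working free enzyme at Monday's pace, shorter than the 1.50 min where the crossing span begins.

    substrate + free enzyme ⇌ complex (K = 1900 /M, k = 58000 /M/s, Ea = 36.0 kJ/mol, ΔH = −29.0 kJ/mol)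
    free enzyme → unfolded enzyme (k = 4.00 × 10⁻⁴ /s, Ea = 251 kJ/mol)
    target + free enzyme ⇌ isomer of the product + free enzyme, rate k3*[free enzyme]*[target] forward; the back reaction follows from the equilibrium constant (K = 3.10, k = 6900 /M/s, Ea = 25.0 kJ/mol, ΔH = −90.0 kJ/mol)
    complex → free enzyme + target (k = 480 /s, Ea = 54.0 kJ/mol)
    (constants at 37 °C)

On the neighbour of Wednesday's with 0.025 mol% free enzyme, hold those working minutes and scale 3.04 /min by the charge: 77.5% substrate should remain. The computed neighbour ends with 77% substrate and 22.3% target.

The data were generated by integration on assumed constants, and the scatter is random.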